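**Plan**

- Retrosynthesis: the quinone is taken back to its hydroquinone, whose carbocycle is cut at the C4–C5 bond. This is possible because the benzoquinone ring carries the furan as its only substituent: ring atoms C1–C4 and both oxygens can come from a furyl-substituted four-membered dione, and the two remaining CH atoms (C5, C6) from a vinyl group.
- Further cuts: ring carbinol–vinyl bond (vinyl Grignard plus furylcyclobutenedione), furan C2–cyclobutene bond (furyllithium plus diisopropyl squarate, then a reductive transposition that puts H on the fourth ring carbon), the ester C–O bond, the side-chain C=C bond (Wittig) and the ketone–CH2 bond (malonate acylation).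
- Forward: the side chain is built on the bromofuran (steps 1–5), the furan is joined to the four-membered ring (6–7), vinyl is added (8), and the silyl ether is exchanged for the 3-methylbut-2-enoate while the quinone is still masked (9–10). The six-membered carbocycle, the only ring formed, closes in step 11, and oxidation comes last (12).
- Stereochemistry: the single (S) centre is set by asymmetric transfer hydrogenation of the β-keto ester with RuCl[(S,S)-TsDPEN](p-cymene); its C–O bond is never broken afterwards.

Key step: step 11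

Assumptions on the chemistry: a nucleophile attacks a donor-substituted cyclobutenedione at the carbonyl that is not the terminus of the donor-substituted enone, and the ring carbinol of every hydroxycyclobutenone forms as both epimers, which are carried on together because that centre is destroyed in step 11.

**Route**

Step 1
Reactants: 1 5-bromofuran-3-carboxylic acid; 2 potassium ethyl malonate (KO2CCH2CO2Et)
Product: 5 ethyl 3-(5-bromofuran-3-yl)-3-oxopropanoate, via acyl imidazolide 3 (not isolated), via acylmalonic half ester 4 (not isolated)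
Conditions: CDI, THF, rt; then 2, MgCl2, Et3N, MeCN, rt to 40 °C; 1 M HCl work-up
Reagents that add atoms: potassium ethyl malonate 2, CCOC(=O)CC(=O)[O-].[K+]
Why: Masamune–Brooks-type decarboxylative Claisen condensation, in which the acyl imidazolide C-acylates the magnesium enolate of the malonate half ester and the acylmalonic acid loses CO2, a standard passage from an aryl carboxylic acid to its β-keto ester that leaves the 2-bromofuran untouched.

Step 2
Reactants: 5 ethyl 3-(5-bromofuran-3-yl)-3-oxopropanoate
Product: 6 ethyl (3S)-3-(5-bromofuran-3-yl)-3-hydroxypropanoate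
Conditions: RuCl[(S,S)-TsDPEN](p-cymene) (1 mol%), HCO2H/Et3N (5:2), CH2Cl2, 30 °C
Reagents that add atoms: none
Why: Noyori asymmetric transfer hydrogenation of a heteroaryl ketone, where the (S,S)-catalyst should deliver hydride to the face that gives the (S)-carbinol when the aryl group outranks the CH2 group (here O > furyl > CH2CO2Et), and the C–Br bond is inert to these conditions.

Step 3
Reactants: 6 ethyl (3S)-3-(5-bromofuran-3-yl)-3-hydroxypropanoate
Product: 7 ethyl (3S)-3-(5-bromofuran-3-yl)-3-(tert-butyldimethylsilyloxy)propanoate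
Conditions: TBSCl, imidazole, DMF, rt
Reagents that add atoms: tert-butyldimethylsilyl chloride, CC(C)(C)[Si](C)(C)Cl
Why: Standard silylation of a secondary alcohol, giving an ether that should survive i-Bu2AlH, the ylide, n-BuLi, the Grignard reagent and brief dilute acid.

Step 4
Reactants: 7 ethyl (3S)-3-(5-bromofuran-3-yl)-3-(tert-butyldimethylsilyloxy)propanoate
Product: 9 (3S)-3-(5-bromofuran-3-yl)-3-(tert-butyldimethylsilyloxy)propanal, via aluminium hemiacetal 8 (not isolated)
Conditions: i-Bu2AlH (1.1 equiv), CH2Cl2, −78 °C; aq. potassium sodium tartrate (KNaC4H4O6)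
Reagents that add atoms: none
Why: Partial reduction of an ester with i-Bu2AlH, in which the aluminium-bound hemiacetal persists at −78 °C and releases the aldehyde only on work-up, so over-reduction should be avoided.

Step 5
Reactants: 9 (3S)-3-(5-bromofuran-3-yl)-3-(tert-butyldimethylsilyloxy)propanal; 10 isopropyltriphenylphosphonium iodide
Product: 11 {[(1S)-1-(5-bromofuran-3-yl)-4-methylpent-3-en-1-yl]oxy}(tert-butyl)dimethylsilane
Conditions: 10, n-BuLi, THF, 0 °C; then 9, −78 °C to rt
Reagents that add atoms: isopropyltriphenylphosphonium iodide 10, CC(C)[P+](c1ccccc1)(c1ccccc1)c1ccccc1.[I-]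
Why: Wittig olefination with the non-stabilised isopropylidene ylide gives the trisubstituted alkene with no E/Z question, low temperature limits β-elimination of the silyloxy group, and the stereocentre is not enolisable.

Step 6
Reactants: 11 {[(1S)-1-(5-bromofuran-3-yl)-4-methylpent-3-en-1-yl]oxy}(tert-butyl)dimethylsilane; 12 diisopropyl squarate
Product: 14 4-{4-[(1S)-1-(tert-butyldimethylsilyloxy)-4-methylpent-3-en-1-yl]furan-2-yl}-4-hydroxy-2,3-di(propan-2-yloxy)cyclobut-2-en-1-one (both epimers at the ring carbinol), via furyllithium 13 (not isolated)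
Conditions: n-BuLi (1.05 equiv), THF, −78 °C; then 12, −78 °C; aq. NH4Cl
Reagents that add atoms: diisopropyl squarate 12, CC(C)OC1=C(OC(C)C)C(=O)C1=O
Why: Bromine–lithium exchange at the furan α-position followed by 1,2-addition of the aryllithium to a squarate ester should stop after one addition, because the carbonyl left in the adduct is a vinylogous ester that does not react at −78 °C.

Step 7
Reactants: 14 4-{4-[(1S)-1-(tert-butyldimethylsilyloxy)-4-methylpent-3-en-1-yl]furan-2-yl}-4-hydroxy-2,3-di(propan-2-yloxy)cyclobut-2-en-1-one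
Product: 16 3-{4-[(1S)-1-(tert-butyldimethylsilyloxy)-4-methylpent-3-en-1-yl]furan-2-yl}cyclobut-3-ene-1,2-dione, via cyclobutenediol 15 (not isolated)
Conditions: i-Bu2AlH (2.5 equiv), CH2Cl2, −78 °C; then 1 M HCl, THF, 0 °C (short contact)
Reagents that add atoms: water, O
Why: Stork–Danheiser-type 1,2-reduction and acidic allylic transposition of a vinylogous ester, in which each carbinol of the diol ionises to an alkoxy-stabilised cyclobutenyl cation that is hydrolysed, so both isopropoxy carbons become C=O and the furyl group and the new hydrogen end up on the two alkene carbons by construction.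

Step 8
Reactants: 16 3-{4-[(1S)-1-(tert-butyldimethylsilyloxy)-4-methylpent-3-en-1-yl]furan-2-yl}cyclobut-3-ene-1,2-dione; 17 vinylmagnesium bromide
Product: 18 3-{4-[(1S)-1-(tert-butyldimethylsilyloxy)-4-methylpent-3-en-1-yl]furan-2-yl}-4-ethenyl-4-hydroxycyclobut-2-en-1-one (both epimers at the ring carbinol)
Conditions: CH2=CHMgBr (1.05 equiv), THF, −78 °C; aq. NH4Cl
Reagents that add atoms: vinylmagnesium bromide 17, C=C[Mg]Br
Why: Grignard 1,2-addition to a cyclobutenedione should favour the carbonyl next to the furyl-bearing carbon, because the other carbonyl is the deactivated end of the push–pull furyl enone, and any adduct of that other carbonyl would give the same hydroquinone on heating and need not be removed.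

Step 9
Reactants: 18 3-{4-[(1S)-1-(tert-butyldimethylsilyloxy)-4-methylpent-3-en-1-yl]furan-2-yl}-4-ethenyl-4-hydroxycyclobut-2-en-1-one
Product: 19 4-ethenyl-4-hydroxy-3-{4-[(1S)-1-hydroxy-4-methylpent-3-en-1-yl]furan-2-yl}cyclobut-2-en-1-one
Conditions: HF·pyridine, pyridine, THF, 0 °C to rt
Reagents that add atoms: none
Why: Fluoride cleavage of a secondary silyl ether under buffered, non-basic conditions should avoid the alkoxide-triggered ring opening of 4-hydroxycyclobutenones.

Step 10
Reactants: 19 4-ethenyl-4-hydroxy-3-{4-[(1S)-1-hydroxy-4-methylpent-3-en-1-yl]furan-2-yl}cyclobut-2-en-1-one; 20 3-methylbut-2-enoyl chloride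
Product: 21 (1S)-1-[5-(4-ethenyl-4-hydroxy-3-oxocyclobut-1-en-1-yl)furan-3-yl]-4-methylpent-3-en-1-yl 3-methylbut-2-enoate (both epimers at the ring carbinol)
Conditions: 20 (1.1 equiv), pyridine, CH2Cl2, 0 °C
Reagents that add atoms: 3-methylbut-2-enoyl chloride 20, CC(C)=CC(=O)Cl
Why: Acylation through the acylpyridinium ion should select the unhindered secondary alcohol over the tertiary α-keto ring carbinol, pyridine instead of a stronger amine limits vinylketene formation and thus deconjugation of the enoate, and the configuration is retained because the C–O bond is not broken.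

Step 11
Reactants: 21 (1S)-1-[5-(4-ethenyl-4-hydroxy-3-oxocyclobut-1-en-1-yl)furan-3-yl]-4-methylpent-3-en-1-yl 3-methylbut-2-enoate
Product: 24 (1S)-1-[5-(2,5-dihydroxyphenyl)furan-3-yl]-4-methylpent-3-en-1-yl 3-methylbut-2-enoate, via dienylketene 22 (not isolated), via cyclohexadienone 23 (not isolated)
Conditions: degassed toluene (0.02 M), 110 °C, Ar
Reagents that add atoms: none
Why: Heating should open the cyclobutenone by conrotatory 4π electrocyclic cleavage of the bond between the carbonyl carbon and the carbinol carbon, giving dienylketene 22. A disrotatory 6π electrocyclisation then joins the ketene carbon to the vinyl terminus, closing the six-membered carbocycle as dienone 23, which enolises to hydroquinone 24; this is the Moore rearrangement of 4-alkenyl-4-hydroxycyclobutenones. The ring is closed in the 6π electrocyclic mode with one new C–C bond, no stereocentre is created, and the side-chain centre is a spectator. The step needs the vinyl group to rotate inward, which is secured by the donor hydroxyl on the same carbon rotating outward (torquoselectivity), so the (Z)-dienylketene forms. A dilute, aprotic, non-nucleophilic medium lets the ketene close on the vinyl group instead of being trapped. The furyl group on C3 could only close a five-membered ring with the ketene and so does not compete, and the enoate ester should be thermally inert at this temperature.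

Step 12
Reactants: 24 (1S)-1-[5-(2,5-dihydroxyphenyl)furan-3-yl]-4-methylpent-3-en-1-yl 3-methylbut-2-enoate
Product: 25 (1S)-1-[5-(3,6-dioxocyclohexa-1,4-dien-1-yl)furan-3-yl]-4-methylpent-3-en-1-yl 3-methylbut-2-enoate
Conditions: Ag2O, MgSO4, Et2O, rt, dark
Reagents that add atoms: none
Why: Oxidation of a free hydroquinone to the quinone with Ag2O runs under neutral, anhydrous conditions without acid or nucleophile, so the furan, the trisubstituted alkene and the ester should be preserved and the sensitive quinone is made only at the very end.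

**Compound list**

1 | 5-bromofuran-3-carboxylic acid | OC(=O)c1coc(Br)c1 | starting material
2 | potassium ethyl malonate (potassium 3-ethoxy-3-oxopropanoate) | CCOC(=O)CC(=O)[O-].[K+] | starting material
3 | (5-bromofuran-3-yl)(1H-imidazol-1-yl)methanone (acyl imidazolide; not isolated) | O=C(c1coc(Br)c1)n1ccnc1 | intermediate
4 | 2-(5-bromofuran-3-carbonyl)-3-ethoxy-3-oxopropanoic acid (acylmalonic half ester; not isolated) | CCOC(=O)C(C(=O)O)C(=O)c1coc(Br)c1 | intermediate
5 | ethyl 3-(5-bromofuran-3-yl)-3-oxopropanoate | CCOC(=O)CC(=O)c1coc(Br)c1 | intermediate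
6 | ethyl (3S)-3-(5-bromofuran-3-yl)-3-hydroxypropanoate | CCOC(=O)C[C@H](O)c1coc(Br)c1 | intermediate
7 | ethyl (3S)-3-(5-bromofuran-3-yl)-3-(tert-butyldimethylsilyloxy)propanoate | CCOC(=O)C[C@H](O[Si](C)(C)C(C)(C)C)c1coc(Br)c1 | intermediate
8 | diisobutylaluminium ethyl hemiacetal of aldehyde 9 (not isolated) | CCOC(O[Al](CC(C)C)CC(C)C)C[C@H](O[Si](C)(C)C(C)(C)C)c1coc(Br)c1 | intermediate
9 | (3S)-3-(5-bromofuran-3-yl)-3-(tert-butyldimethylsilyloxy)propanal | O=CC[C@H](O[Si](C)(C)C(C)(C)C)c1coc(Br)c1 | intermediate
10 | isopropyltriphenylphosphonium iodide | CC(C)[P+](c1ccccc1)(c1ccccc1)c1ccccc1.[I-] | starting material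
11 | {[(1S)-1-(5-bromofuran-3-yl)-4-methylpent-3-en-1-yl]oxy}(tert-butyl)dimethylsilane | CC(C)=CC[C@H](O[Si](C)(C)C(C)(C)C)c1coc(Br)c1 | intermediate
12 | diisopropyl squarate (3,4-di(propan-2-yloxy)cyclobut-3-ene-1,2-dione) | CC(C)OC1=C(OC(C)C)C(=O)C1=O | starting material
13 | {4-[(1S)-1-(tert-butyldimethylsilyloxy)-4-methylpent-3-en-1-yl]furan-2-yl}lithium (not isolated) | CC(C)=CC[C@H](O[Si](C)(C)C(C)(C)C)c1coc([Li])c1 | intermediate
14 | 4-{4-[(1S)-1-(tert-butyldimethylsilyloxy)-4-methylpent-3-en-1-yl]furan-2-yl}-4-hydroxy-2,3-di(propan-2-yloxy)cyclobut-2-en-1-one, both epimers at the ring carbinol | CC(C)=CC[C@H](O[Si](C)(C)C(C)(C)C)c1coc(C2(O)C(OC(C)C)=C(OC(C)C)C2=O)c1 | intermediate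
15 | 1-{4-[(1S)-1-(tert-butyldimethylsilyloxy)-4-methylpent-3-en-1-yl]furan-2-yl}-2,3-di(propan-2-yloxy)cyclobut-2-ene-1,4-diol, mixture of ring stereoisomers (not isolated) | CC(C)=CC[C@H](O[Si](C)(C)C(C)(C)C)c1coc(C2(O)C(OC(C)C)=C(OC(C)C)C2O)c1 | intermediate
16 | 3-{4-[(1S)-1-(tert-butyldimethylsilyloxy)-4-methylpent-3-en-1-yl]furan-2-yl}cyclobut-3-ene-1,2-dione | CC(C)=CC[C@H](O[Si](C)(C)C(C)(C)C)c1coc(C2=CC(=O)C2=O)c1 | intermediate
17 | vinylmagnesium bromide | C=C[Mg]Br | starting material
18 | 3-{4-[(1S)-1-(tert-butyldimethylsilyloxy)-4-methylpent-3-en-1-yl]furan-2-yl}-4-ethenyl-4-hydroxycyclobut-2-en-1-one, both epimers at the ring carbinol | CC(C)=CC[C@H](O[Si](C)(C)C(C)(C)C)c1coc(C2=CC(=O)C2(O)C=C)c1 | intermediate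
19 | 4-ethenyl-4-hydroxy-3-{4-[(1S)-1-hydroxy-4-methylpent-3-en-1-yl]furan-2-yl}cyclobut-2-en-1-one, both epimers at the ring carbinol | CC(C)=CC[C@H](O)c1coc(C2=CC(=O)C2(O)C=C)c1 | intermediate
20 | 3-methylbut-2-enoyl chloride | CC(C)=CC(=O)Cl | starting material
21 | (1S)-1-[5-(4-ethenyl-4-hydroxy-3-oxocyclobut-1-en-1-yl)furan-3-yl]-4-methylpent-3-en-1-yl 3-methylbut-2-enoate, both epimers at the ring carbinol (key-step precursor) | CC(C)=CC[C@H](OC(=O)C=C(C)C)c1coc(C2=CC(=O)C2(O)C=C)c1 | intermediate
22 | (1S)-1-{5-[(3Z)-4-hydroxy-1-oxohexa-1,3,5-trien-3-yl]furan-3-yl}-4-methylpent-3-en-1-yl 3-methylbut-2-enoate (dienylketene; not isolated) | CC(C)=CC[C@H](OC(=O)C=C(C)C)c1coc(/C(C=C=O)=C(\O)C=C)c1 | intermediate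
23 | (1S)-1-[5-(6-hydroxy-3-oxocyclohexa-1,5-dien-1-yl)furan-3-yl]-4-methylpent-3-en-1-yl 3-methylbut-2-enoate (cyclohexadienone; not isolated) | CC(C)=CC[C@H](OC(=O)C=C(C)C)c1coc(C2=CC(=O)CC=C2O)c1 | intermediate
24 | (1S)-1-[5-(2,5-dihydroxyphenyl)furan-3-yl]-4-methylpent-3-en-1-yl 3-methylbut-2-enoate (key-step product) | CC(C)=CC[C@H](OC(=O)C=C(C)C)c1coc(-c2cc(O)ccc2O)c1 | intermediate
25 | (1S)-1-[5-(3,6-dioxocyclohexa-1,4-dien-1-yl)furan-3-yl]-4-methylpent-3-en-1-yl 3-methylbut-2-enoate | CC(C)=CC[C@H](OC(=O)C=C(C)C)c1coc(C2=CC(=O)C=CC2=O)c1 | target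

**Step count and risks**

Total steps: 12. Longest linear sequence: 12 steps (1 to 25); all other partners are commercial.

Step 7 is the most likely to fail. The 1,2-reduction of the hindered vinylogous ester carbonyl may be incomplete, the silyl ether or the electron-rich furan may not survive the acid-mediated double transposition, or the monosubstituted dione may degrade on isolation. The fallback brings the furan in last; it sets out from 12 and 11 and comes back at 18, bypassing 14–16. Reduction of 12 with LiAlH(Ot-Bu)3 (THF, −78 to 0 °C) would give 4-hydroxy-2,3-di(propan-2-yloxy)cyclobut-2-en-1-one F1, hydrolysed in the same flask with aqueous HCl to 3-(propan-2-yloxy)cyclobut-3-ene-1,2-dione F2. CH2=CHMgBr (17, THF, −78 °C) should add to the carbonyl next to the alkoxy-bearing carbon, the other one being a vinylogous ester, to give 4-ethenyl-4-hydroxy-3-(propan-2-yloxy)cyclobut-2-en-1-one F3, which is silylated (Me3SiCl, Et3N) to 4-ethenyl-3-(propan-2-yloxy)-4-(trimethylsilyloxy)cyclobut-2-en-1-one F4. Furyllithium 13, made from 11 as in step 6, then adds to the vinylogous ester carbonyl of F4 to give the tertiary carbinol 1-{4-[(1S)-1-(tert-butyldimethylsilyloxy)-4-methylpent-3-en-1-yl]furan-2-yl}-4-ethenyl-3-(propan-2-yloxy)-4-(trimethylsilyloxy)cyclobut-2-en-1-ol F5. Dilute HCl should then effect the Stork–Danheiser-type 1,3-transposition with loss of propan-2-ol and of the trimethylsilyl group, giving 18.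

Step 10 is second. Site selectivity between the two hydroxyl groups may be lost (acylation of the tertiary ring carbinol), the base may trigger rearrangement of the hydroxycyclobutenone, or the enoate may deconjugate through a vinylketene. The fallback moves the protecting-group exchange to a stage with a single hydroxyl; it sets out from 16 and comes back at 21. HF·pyridine would convert 16 into 3-{4-[(1S)-1-hydroxy-4-methylpent-3-en-1-yl]furan-2-yl}cyclobut-3-ene-1,2-dione F6. Acylation with 20 and pyridine would give (1S)-1-[5-(3,4-dioxocyclobut-1-en-1-yl)furan-3-yl]-4-methylpent-3-en-1-yl 3-methylbut-2-enoate F7. CH2=CHMgBr at −78 °C, which should attack the strained dione carbonyl far faster than the hindered enoate, then leads to 21.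

Step 11 is third. The furylic ester may ionise or eliminate at the temperature needed for ring opening, or the ketene may be intercepted by a hydroxyl group before the 6π closure. The fallback runs the rearrangement on the silyl ether and installs the ester at the end; it sets out from 18 and comes back at 25. Thermolysis of 18 under the same conditions should give 2-{4-[(1S)-1-(tert-butyldimethylsilyloxy)-4-methylpent-3-en-1-yl]furan-2-yl}benzene-1,4-diol F8. Ag2O would oxidise it to 2-{4-[(1S)-1-(tert-butyldimethylsilyloxy)-4-methylpent-3-en-1-yl]furan-2-yl}cyclohexa-2,5-diene-1,4-dione F9, and HF·pyridine would free 2-{4-[(1S)-1-hydroxy-4-methylpent-3-en-1-yl]furan-2-yl}cyclohexa-2,5-diene-1,4-dione F10. Acylation with 20 and pyridine then gives 25; the price is that the last two operations run on the electrophilic quinone.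

**Further compounds**

F1 | step 7 | 4-hydroxy-2,3-di(propan-2-yloxy)cyclobut-2-en-1-one | CC(C)OC1=C(OC(C)C)C(O)C1=O
F2 | step 7 | 3-(propan-2-yloxy)cyclobut-3-ene-1,2-dione | CC(C)OC1=CC(=O)C1=O
F3 | step 7 | 4-ethenyl-4-hydroxy-3-(propan-2-yloxy)cyclobut-2-en-1-one | CC(C)OC1=CC(=O)C1(O)C=C
F4 | step 7 | 4-ethenyl-3-(propan-2-yloxy)-4-(trimethylsilyloxy)cyclobut-2-en-1-one | CC(C)OC1=CC(=O)C1(O[Si](C)(C)C)C=C
F5 | step 7 | 1-{4-[(1S)-1-(tert-butyldimethylsilyloxy)-4-methylpent-3-en-1-yl]furan-2-yl}-4-ethenyl-3-(propan-2-yloxy)-4-(trimethylsilyloxy)cyclobut-2-en-1-ol | CC(C)=CC[C@H](O[Si](C)(C)C(C)(C)C)c1coc(C2(O)C=C(OC(C)C)C2(O[Si](C)(C)C)C=C)c1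
F6 | step 10 | 3-{4-[(1S)-1-hydroxy-4-methylpent-3-en-1-yl]furan-2-yl}cyclobut-3-ene-1,2-dione | CC(C)=CC[C@H](O)c1coc(C2=CC(=O)C2=O)c1
F7 | step 10 | (1S)-1-[5-(3,4-dioxocyclobut-1-en-1-yl)furan-3-yl]-4-methylpent-3-en-1-yl 3-methylbut-2-enoate | CC(C)=CC[C@H](OC(=O)C=C(C)C)c1coc(C2=CC(=O)C2=O)c1
F8 | step 11 | 2-{4-[(1S)-1-(tert-butyldimethylsilyloxy)-4-methylpent-3-en-1-yl]furan-2-yl}benzene-1,4-diol | CC(C)=CC[C@H](O[Si](C)(C)C(C)(C)C)c1coc(-c2cc(O)ccc2O)c1
F9 | step 11 | 2-{4-[(1S)-1-(tert-butyldimethylsilyloxy)-4-methylpent-3-en-1-yl]furan-2-yl}cyclohexa-2,5-diene-1,4-dione | CC(C)=CC[C@H](O[Si](C)(C)C(C)(C)C)c1coc(C2=CC(=O)C=CC2=O)c1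
F10 | step 11 | 2-{4-[(1S)-1-hydroxy-4-methylpent-3-en-1-yl]furan-2-yl}cyclohexa-2,5-diene-1,4-dione | CC(C)=CC[C@H](O)c1coc(C2=CC(=O)C=CC2=O)c1
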